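**Strategy**

Ring A carries six substituents: oxygens on C2, C4 and C6, separated by the C1 methyl, the C3 isobutyryl group and C5, which bears the methine C7. An arene of this kind falls out of the union of a vinylketene with an ynol ether, so ring A is cut at C4–C5 and C6–C1. A single thermal Danheiser benzannulation of 3-ethoxy-2-methylcyclobutenone with a triisopropylsiloxyalkyne assembles the whole ring, its oxygens emerging as OH, OEt and OSi and C3 staying free for a Fries acylation. The siloxyalkyne already holds ring B (as methyl enol ether) and the C7 stereocentre, set beforehand by asymmetric conjugate alkynylation of isobutylidenesyncarpic acid.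

Key step: step 6

**Remarks on the chemistry (assumptions)**

- Atom labels: ring A carbons C1–C6 as in the target (C1 methyl, C3 acyl, C5 bearing C7); ring B atoms are primed (C2' bears C7, C1' and C3' flank it, C5' is the ketone between the two CMe2 groups).
- The target is (S) at C7 (priority: ring B carbon > aryl > i-Pr > H). The silylalkyne intermediates 6 and 7 have the same spatial arrangement but are named (R), because silicon raises the priority of the alkynyl group.
- The sense of induction of the rhodium catalyst in step 2 is assigned by analogy; if a first run shows the opposite sense, the mirror-image ligand would be used.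
- Syncarpic acid is taken as purchasable; ketene is generated from acetone in a ketene generator and used directly.
- The vinylketene formed from the cyclobutenone is the 1-ethoxyvinyl isomer (ethoxy on the internal vinyl carbon); this is what places OEt at C2 of ring A.

**Route**

Step 1
Reactants: 1 syncarpic acid; 2 isobutyraldehyde
Product: 4 isobutylidenesyncarpic acid (2,2,4,4-tetramethyl-6-(2-methylpropylidene)cyclohexane-1,3,5-trione), via piperidine Mannich adduct 3 (not isolated)
Conditions: piperidine (1.05 equiv), CH2Cl2, rt; then 1 M HCl, 0 °C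
Reagents that add atoms: none
Why: Knoevenagel condensation run through the piperidine Mannich adduct, which stores the very electrophilic alkylidene and so suppresses addition of a second molecule of 1, followed by acid-triggered elimination of piperidinium (retro-Mannich type); the exocyclic alkene is flanked by two equivalent carbonyls, so no alkene isomers arise and no stereocentre is formed.

Step 2
Reactants: 4 isobutylidenesyncarpic acid; 5 trimethylsilylacetylene
Product: 6 3-hydroxy-4,4,6,6-tetramethyl-2-[(3R)-4-methyl-1-(trimethylsilyl)pent-1-yn-3-yl]cyclohex-2-ene-1,5-dione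
Conditions: [Rh(OAc)(C2H4)2]2 (2.5 mol %), (R)-DTBM-SEGPHOS (5.5 mol %), 5 (2 equiv), 1,4-dioxane, 25–40 °C
Reagents that add atoms: none
Why: Rhodium-catalysed asymmetric conjugate alkynylation (1,4-addition of a monovalent rhodium acetylide), a reaction type established for alkylidene Meldrum's acids and enones and applied here to a doubly activated alkylidene whose carbonyls are locked s-cis; the chiral bisphosphine makes the catalyst distinguish the enantiotopic faces of trigonal C7 (i-Pr against H), delivery of the alkynyl group to the Re face (ring B carbon > i-Pr > H) sets C7 as in (R)-6 under catalyst control, and the acidic enol product protonates the rhodium enolate so that turnover needs no added base that could deconjugate 4.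

Step 3
Reactants: 6 silylalkyne enol
Product: 8 3-methoxy-4,4,6,6-tetramethyl-2-[(3S)-4-methylpent-1-yn-3-yl]cyclohex-2-ene-1,5-dione, via silylated methyl enol ether 7 (not isolated)
Conditions: Me3SiCHN2 (1.3 equiv), MeOH–toluene, 0 °C → rt; then K2CO3 (0.2 equiv), MeOH, rt
Reagents that add atoms: trimethylsilyldiazomethane, C[Si](C)(C)C=[N+]=[N-]
Why: Diazoalkane O-methylation of the acidic vinylogous acid (oxygen-selective, and the two enol oxygens are equivalent, so one enol ether results) followed in the same pot by carbonate-mediated methanolytic protodesilylation of the alkynylsilane, for which methanol is a degenerate partner of the methyl enol ether; masking the enol first removes the nucleophile that could otherwise add to the freed alkyne, and the non-acidic C7–H is untouched (the descriptor changes from R to S only because silicon leaves the priority sequence).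

Step 4
Reactants: 8 terminal alkyne
Product: 11 3-methoxy-4,4,6,6-tetramethyl-2-[(3S)-4-methyl-1-(triisopropylsilyloxy)pent-1-yn-3-yl]cyclohex-2-ene-1,5-dione, via lithium acetylide 9 (not isolated), via lithium ynolate 10 (not isolated)
Conditions: t-BuOOH (1.1 equiv), LiHMDS (2.1 equiv), THF, −78 → 0 °C; then i-Pr3SiOTf (1.2 equiv), −78 °C
Reagents that add atoms: tert-butyl hydroperoxide (used as its lithium salt), CC(C)(C)OO; triisopropylsilyl trifluoromethanesulfonate, CC(C)[Si](OS(=O)(=O)C(F)(F)F)(C(C)C)C(C)C
Why: Oxidation of a lithium acetylide with lithium tert-butyl peroxide (electrophilic oxygen transfer to carbon) gives the lithium ynolate, which the bulky silyl triflate captures on oxygen to give the thermally robust triisopropylsilyl ynol ether; the amide base is non-nucleophilic, ring B has no enolisable hydrogen and its carbonyls are either a vinylogous ester or flanked by two quaternary carbons, and the C7–H is many pKa units less acidic than the alkyne C–H, so C7 should keep its configuration.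

Step 5
Reactants: 12 acetone; 13 1-ethoxyprop-1-yne
Product: 15 3-ethoxy-2-methylcyclobut-2-en-1-one, via ketene 14 (not isolated)
Conditions: acetone pyrolysis (ketene generator, about 700 °C); gas stream passed into 13, CH2Cl2, 0 °C → rt
Reagents that add atoms: none
Why: Thermal [2+2] cycloaddition of ketene with an ynol ether, a known cyclobutenone synthesis; the nucleophilic methyl-bearing alkyne carbon bonds to the ketene carbonyl carbon, which fixes methyl at C2 and ethoxy at C3 of the four-membered ring.

Step 6
Reactants: 11 siloxyalkyne; 15 3-ethoxy-2-methylcyclobut-2-en-1-one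
Product: 20 2-{(1S)-1-[4-ethoxy-6-hydroxy-3-methyl-2-(triisopropylsilyloxy)phenyl]-2-methylpropyl}-3-methoxy-4,4,6,6-tetramethylcyclohex-2-ene-1,5-dione, via vinylketene 16 (not isolated), via vinylcyclobutenone 17 (not isolated), via dienylketene 18 (not isolated), via cyclohexadienone 19 (not isolated)
Conditions: 15 (1.3 equiv), toluene (degassed), 80 → 110 °C, sealed tube, Ar
Reagents that add atoms: none
Why: Heating opens 15 by reversible 4π electrocyclic ring opening to the (1-ethoxyvinyl)ketene 16, whose ketene C=C adds [2+2] to the siloxyalkyne of 11 to give the 4-vinylcyclobutenone 17 (forming C4–C5 and C6–C1); a second 4π opening gives dienylketene 18, which closes to dienone 19 and tautomerises to phenol 20. The closest known reaction is the Danheiser benzannulation of cyclobutenones with trialkylsiloxyalkynes, which gives resorcinol monosilyl ethers with this substituent placement. Ring A is closed by the thermal disrotatory 6π electrocyclisation of 18, which re-forms the C3–C4 bond that was broken when 15 opened. No stereocentre is created (the quaternary carbon of 17 is lost on ring opening), and C7, already set, should survive because the conditions are neutral and aprotic and its C–H is only weakly acidic. The selectivity needed is the orientation of the [2+2] step, ketene carbonyl carbon to the alkyne carbon that bears C7, and it is secured by the polarisation of the siloxyalkyne, whose carbon remote from oxygen is the nucleophilic one. Ring B is carried as a methyl enol ether without O–H or enolisable C–H so that nothing in 11 traps the ketenes, the triisopropylsilyl group suppresses the 1,3-silyl shift to a silylketene, and 15 rather than 11 is used in slight excess to limit acylation of the new phenol.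

Step 7
Reactants: 20 ring A phenol
Product: 21 5-ethoxy-2-[(1S)-1-(2-methoxy-3,3,5,5-tetramethyl-4,6-dioxocyclohex-1-en-1-yl)-2-methylpropyl]-4-methyl-3-(triisopropylsilyloxy)phenyl 2-methylpropanoate
Conditions: i-PrCOCl (1.3 equiv), Et3N, DMAP (cat.), CH2Cl2, 0 °C → rt
Reagents that add atoms: 2-methylpropanoyl chloride, CC(C)C(Cl)=O
Why: Nucleophile-catalysed O-acylation (esterification) of the single free hydroxyl, the C4 phenol; no other O–H is present.

Step 8
Reactants: 21 aryl isobutyrate
Product: 22 2-{(1S)-1-[4-ethoxy-6-hydroxy-3-methyl-5-(2-methylpropanoyl)-2-(triisopropylsilyloxy)phenyl]-2-methylpropyl}-3-methoxy-4,4,6,6-tetramethylcyclohex-2-ene-1,5-dione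
Conditions: TiCl4 (3 equiv), ClCH2CH2Cl, 0 → 40 °C; then 1 M HCl
Reagents that add atoms: none
Why: Fries rearrangement in which TiCl4 ionises the aryl ester and the acylium ion returns to C3, the only unsubstituted ring carbon (ortho to O4 and O2, para to O6), where the product is held as a titanium chelate of the ortho-hydroxy ketone; every acyl-transfer pathway converges on C3, and any ether loss under the Lewis acid only anticipates steps 9 and 10.

Step 9
Reactants: 22 ortho-hydroxy ketone
Product: 23 3-hydroxy-4,4,6,6-tetramethyl-2-{(1S)-1-[4,6-dihydroxy-3-methyl-5-(2-methylpropanoyl)-2-(triisopropylsilyloxy)phenyl]-2-methylpropyl}cyclohex-2-ene-1,5-dione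
Conditions: BBr3 (5 equiv), CH2Cl2, −78 → 0 °C; then H2O, 0 °C
Reagents that add atoms: none
Why: Boron tribromide dealkylation in which coordination to the C2 ether oxygen next to the C3 ketone and to the ring B vinylogous ester turns ethyl and methyl into leaving groups for bromide attack (SN2), hydrolysis then releasing the C2 phenol and the ring B enol; the hindered aryl silyl ether at C6 should persist at low temperature and keeps O6 from condensing with ring B, while any material that does lose it is already 24.

Step 10
Reactants: 23 silyl ether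
Product: 24 3-hydroxy-4,4,6,6-tetramethyl-2-{(1S)-2-methyl-1-[2,4,6-trihydroxy-3-methyl-5-(2-methylpropanoyl)phenyl]propyl}cyclohex-2-ene-1,5-dione (CNP0210316.1)
Conditions: n-Bu4NF (3 equiv), AcOH (3 equiv), THF, 0 °C; pH 3 work-up
Reagents that add atoms: none
Why: Fluoride-induced cleavage of the aryl silyl ether driven by Si–F bond formation, buffered with acetic acid so that the acidic phenol–triketone and its benzylic C7 stereocentre are not held as free anions; no other group in 23 reacts with fluoride.

**Compound list**

1 | syncarpic acid (2,2,4,4-tetramethylcyclohexane-1,3,5-trione) | CC1(C)C(=O)CC(=O)C(C)(C)C1=O | starting material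
2 | isobutyraldehyde (2-methylpropanal) | CC(C)C=O | starting material
3 | 3-hydroxy-4,4,6,6-tetramethyl-2-[2-methyl-1-(piperidin-1-yl)propyl]cyclohex-2-ene-1,5-dione (racemic Mannich adduct) | CC(C)C(N1CCCCC1)C2=C(O)C(C)(C)C(=O)C(C)(C)C2=O | intermediate
4 | isobutylidenesyncarpic acid (2,2,4,4-tetramethyl-6-(2-methylpropylidene)cyclohexane-1,3,5-trione) | CC(C)C=C1C(=O)C(C)(C)C(=O)C(C)(C)C1=O | intermediate
5 | trimethylsilylacetylene | C#C[Si](C)(C)C | starting material
6 | 3-hydroxy-4,4,6,6-tetramethyl-2-[(3R)-4-methyl-1-(trimethylsilyl)pent-1-yn-3-yl]cyclohex-2-ene-1,5-dione | CC(C)[C@@H](C#C[Si](C)(C)C)C1=C(O)C(C)(C)C(=O)C(C)(C)C1=O | intermediate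
7 | 3-methoxy-4,4,6,6-tetramethyl-2-[(3R)-4-methyl-1-(trimethylsilyl)pent-1-yn-3-yl]cyclohex-2-ene-1,5-dione | CC(C)[C@@H](C#C[Si](C)(C)C)C1=C(OC)C(C)(C)C(=O)C(C)(C)C1=O | intermediate
8 | 3-methoxy-4,4,6,6-tetramethyl-2-[(3S)-4-methylpent-1-yn-3-yl]cyclohex-2-ene-1,5-dione | CC(C)[C@@H](C#C)C1=C(OC)C(C)(C)C(=O)C(C)(C)C1=O | intermediate
9 | lithium acetylide of 8 (C7 as in 8) | CC(C)[C@@H](C#C[Li])C1=C(OC)C(C)(C)C(=O)C(C)(C)C1=O | intermediate
10 | lithium ynolate derived from 9 (C7 as in 8) | CC(C)[C@@H](C#CO[Li])C1=C(OC)C(C)(C)C(=O)C(C)(C)C1=O | intermediate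
11 | 3-methoxy-4,4,6,6-tetramethyl-2-[(3S)-4-methyl-1-(triisopropylsilyloxy)pent-1-yn-3-yl]cyclohex-2-ene-1,5-dione | CC(C)[Si](C(C)C)(C(C)C)OC#C[C@H](C(C)C)C1=C(OC)C(C)(C)C(=O)C(C)(C)C1=O | intermediate
12 | acetone | CC(C)=O | starting material
13 | 1-ethoxyprop-1-yne | CCOC#CC | starting material
14 | ketene | C=C=O | intermediate
15 | 3-ethoxy-2-methylcyclobut-2-en-1-one | CCOC1=C(C)C(=O)C1 | intermediate
16 | 3-ethoxy-2-methylbuta-1,3-dien-1-one ((1-ethoxyvinyl)methylketene) | C=C(OCC)C(C)=C=O | intermediate
17 | 4-(1-ethoxyethenyl)-4-methyl-3-(triisopropylsilyloxy)cyclobut-2-en-1-one carrying at C2 the C7 unit of 11 (C7 as in 11; both epimers at the ring quaternary carbon) | CC(C)[C@@H](C1=C(O[Si](C(C)C)(C(C)C)C(C)C)C(C)(C(OCC)=C)C1=O)C2=C(OC)C(C)(C)C(=O)C(C)(C)C2=O | intermediate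
18 | 5-ethoxy-4-methyl-3-(triisopropylsilyloxy)hexa-1,3,5-trien-1-one carrying at C2 the C7 unit of 11 (ketene and ethoxyvinyl ends cis; C7 as in 11) | CC(C)[C@@H](C(=C=O)/C(O[Si](C(C)C)(C(C)C)C(C)C)=C(/C)C(OCC)=C)C1=C(OC)C(C)(C)C(=O)C(C)(C)C1=O | intermediate
19 | 5-ethoxy-4-methyl-3-(triisopropylsilyloxy)cyclohexa-2,4-dien-1-one carrying at C2 the C7 unit of 11 (C7 as in 11) | CC(C)[C@@H](C1=C(O[Si](C(C)C)(C(C)C)C(C)C)C(C)=C(OCC)CC1=O)C2=C(OC)C(C)(C)C(=O)C(C)(C)C2=O | intermediate
20 | 2-{(1S)-1-[4-ethoxy-6-hydroxy-3-methyl-2-(triisopropylsilyloxy)phenyl]-2-methylpropyl}-3-methoxy-4,4,6,6-tetramethylcyclohex-2-ene-1,5-dione | Cc1c(OCC)cc(O)c([C@@H](C2=C(OC)C(C)(C)C(=O)C(C)(C)C2=O)C(C)C)c1O[Si](C(C)C)(C(C)C)C(C)C | intermediate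
21 | 5-ethoxy-2-[(1S)-1-(2-methoxy-3,3,5,5-tetramethyl-4,6-dioxocyclohex-1-en-1-yl)-2-methylpropyl]-4-methyl-3-(triisopropylsilyloxy)phenyl 2-methylpropanoate | Cc1c(OCC)cc(OC(=O)C(C)C)c([C@@H](C2=C(OC)C(C)(C)C(=O)C(C)(C)C2=O)C(C)C)c1O[Si](C(C)C)(C(C)C)C(C)C | intermediate
22 | 2-{(1S)-1-[4-ethoxy-6-hydroxy-3-methyl-5-(2-methylpropanoyl)-2-(triisopropylsilyloxy)phenyl]-2-methylpropyl}-3-methoxy-4,4,6,6-tetramethylcyclohex-2-ene-1,5-dione | Cc1c(OCC)c(C(=O)C(C)C)c(O)c([C@@H](C2=C(OC)C(C)(C)C(=O)C(C)(C)C2=O)C(C)C)c1O[Si](C(C)C)(C(C)C)C(C)C | intermediate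
23 | 3-hydroxy-4,4,6,6-tetramethyl-2-{(1S)-1-[4,6-dihydroxy-3-methyl-5-(2-methylpropanoyl)-2-(triisopropylsilyloxy)phenyl]-2-methylpropyl}cyclohex-2-ene-1,5-dione | Cc1c(O)c(C(=O)C(C)C)c(O)c([C@@H](C2=C(O)C(C)(C)C(=O)C(C)(C)C2=O)C(C)C)c1O[Si](C(C)C)(C(C)C)C(C)C | intermediate
24 | 3-hydroxy-4,4,6,6-tetramethyl-2-{(1S)-2-methyl-1-[2,4,6-trihydroxy-3-methyl-5-(2-methylpropanoyl)phenyl]propyl}cyclohex-2-ene-1,5-dione (CNP0210316.1) | Cc1c(O)c(C(=O)C(C)C)c(O)c([C@@H](C2=C(O)C(C)(C)C(=O)C(C)(C)C2=O)C(C)C)c1O | target

**Step count**

Total: 10 steps (telescoped operations counted once). Longest linear sequence: 9 steps (steps 1–4 and 6–10); step 5 is a one-step branch.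

**Steps most likely to fail, with fallbacks**

1. Step 6 (benzannulation). The alkoxy-substituted vinylketene may be intercepted too slowly by the hindered, α-branched siloxyalkyne, so that ketene dimerisation, acylation of the product phenol or thermal loss of the siloxyalkyne takes over. The fallback gives up the pericyclic construction of ring A and forms the C5–C7 bond instead. It sets out from 4 and returns at 24. Commercial 2,4,6-trihydroxytoluene is C-acylated (isobutyryl chloride, AlCl3, nitrobenzene, Friedel–Crafts) to 1-(2,4,6-trihydroxy-3-methylphenyl)-2-methylpropan-1-one F1. Its only free ring carbon adds to the alkylidene of 4 (THF, rt, catalytic NaH if needed; Michael-type Friedel–Crafts alkylation) to give racemic 24 F2. The enantiomers are separated by preparative chromatography on a chiral stationary phase to give 24.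

2. Step 4 (acetylide oxidation and silylation). The lithium acetylide or the ynolate may add to a ring B carbonyl of a second molecule, or the peroxide anion may attack the vinylogous ester, faster than oxygen is transferred. The fallback carries ring B through this stage as its own lithium enolate, which removes the electrophilic vinylogous ester. It sets out from 6 and returns at 20. Methanolysis of 6 (K2CO3, MeOH, then acidification) gives 3-hydroxy-4,4,6,6-tetramethyl-2-[(3S)-4-methylpent-1-yn-3-yl]cyclohex-2-ene-1,5-dione F3. Double deprotonation (LiHMDS, 3.2 equiv in all, with t-BuOOH, THF, −78 → 0 °C), oxidation and double silylation (i-Pr3SiOTf, 2.3 equiv) give 4,4,6,6-tetramethyl-2-[(3S)-4-methyl-1-(triisopropylsilyloxy)pent-1-yn-3-yl]-3-(triisopropylsilyloxy)cyclohex-2-ene-1,5-dione F4. Benzannulation with 15 under the conditions of step 6 gives the ring A phenol with ring B as its triisopropylsilyl enol ether F5. Mild hydrolysis of the vinylogous silyl ester (AcOH–THF–H2O, rt) leaves the aryl silyl ether and gives the ring A phenol with free ring B enol F6. One equivalent of Me3SiCHN2 in MeOH–toluene methylates the far more acidic enol and not the hindered phenol, giving 20.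

3. Step 2 (asymmetric alkynylation). The catalyst may discriminate the faces of C7 poorly on this acceptor, or stall through slow protonolysis of the rhodium enolate, alkyne dimerisation or deconjugation of 4. The fallback separates bond formation from stereocontrol. It sets out from 4 and returns at 6. Addition of (trimethylsilyl)ethynylmagnesium chloride (from 5 and i-PrMgCl, THF, −78 °C), which can only add 1,4 because both carbonyls are neopentyl-flanked, gives racemic 6 F7. The enantiomers are separated by preparative chromatography on a chiral stationary phase, and the (R)-enantiomer 6 is carried on.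

**Further compounds**

F1 | step 6 | 1-(2,4,6-trihydroxy-3-methylphenyl)-2-methylpropan-1-one | Cc1c(O)cc(O)c(C(=O)C(C)C)c1O
F2 | step 6 | racemic 24 | Cc1c(O)c(C(=O)C(C)C)c(O)c(C(C2=C(O)C(C)(C)C(=O)C(C)(C)C2=O)C(C)C)c1O
F3 | step 4 | 3-hydroxy-4,4,6,6-tetramethyl-2-[(3S)-4-methylpent-1-yn-3-yl]cyclohex-2-ene-1,5-dione | CC(C)[C@@H](C#C)C1=C(O)C(C)(C)C(=O)C(C)(C)C1=O
F4 | step 4 | 4,4,6,6-tetramethyl-2-[(3S)-4-methyl-1-(triisopropylsilyloxy)pent-1-yn-3-yl]-3-(triisopropylsilyloxy)cyclohex-2-ene-1,5-dione | CC(C)[C@@H](C#CO[Si](C(C)C)(C(C)C)C(C)C)C1=C(O[Si](C(C)C)(C(C)C)C(C)C)C(C)(C)C(=O)C(C)(C)C1=O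
F5 | step 4 | 2-{(1S)-1-[4-ethoxy-6-hydroxy-3-methyl-2-(triisopropylsilyloxy)phenyl]-2-methylpropyl}-4,4,6,6-tetramethyl-3-(triisopropylsilyloxy)cyclohex-2-ene-1,5-dione | Cc1c(OCC)cc(O)c([C@@H](C2=C(O[Si](C(C)C)(C(C)C)C(C)C)C(C)(C)C(=O)C(C)(C)C2=O)C(C)C)c1O[Si](C(C)C)(C(C)C)C(C)C
F6 | step 4 | 2-{(1S)-1-[4-ethoxy-6-hydroxy-3-methyl-2-(triisopropylsilyloxy)phenyl]-2-methylpropyl}-3-hydroxy-4,4,6,6-tetramethylcyclohex-2-ene-1,5-dione | Cc1c(OCC)cc(O)c([C@@H](C2=C(O)C(C)(C)C(=O)C(C)(C)C2=O)C(C)C)c1O[Si](C(C)C)(C(C)C)C(C)C
F7 | step 2 | racemic 6 | CC(C)C(C#C[Si](C)(C)C)C1=C(O)C(C)(C)C(=O)C(C)(C)C1=O
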